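905 molecules of starting material were converted per enzyme charged in the dusk run, reckoned from the target and the isomer of the product read at 40.0 min. In these flasks enzyme turns starting material into target, and target goes on to isomer of the product. The two peaks together therefore count the fraction of the charge used, and one minus that count is the fraction left.

| flask | starting material | second substrate | capture agent | enzyme | remark | time |
|---|---|---|---|---|---|---|
| dusk | 0.14 M | 0.070 M | 7 mM | 28 µM | run made earlier |  |
| spring | 0.14 M | 0.070 M | 7 mM | 39 µM | run made earlier |  |
| midnight | 0.14 M | 0.070 M | 7 mM | 62 µM | run made earlier |  |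
| alpha | 0.14 M | 0.0700 M (fed, over 1.5 min) | 7.00 mM | 28 µM | all else is in the flask from the start; the feed brings no volume worth counting | 40 min |
| epsilon | 0.14 M (fed, over 15 min) | 0.0700 M | 7.00 mM | 28 µM | all else is in the flask from the start; the feed brings no volume worth counting | 40 min |
| theta | 0.14 M | 0.0700 M | 7.00 mM | 28 µM | everything together at the start | 40 min |
| gamma | 0.14 M | 0.0700 M (fed, over 15 min) | 7.00 mM | 28 µM | all else is in the flask from the start; the feed brings no volume worth counting | 40 min |

| run | time / min | isomer of the product / % | target / % |
|---|---|---|---|
| dusk | 4.00 | 0 | 8.3 |
| dusk | 10.0 | 2.5 | 13.2 |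
| dusk | 20.0 | 6.7 | 10.4 |
| dusk | 30.0 | 8.3 | 10.2 |
| dusk | 40.0 | 9.7 | 8.4 |
| spring | 2.00 | 0.4 | 7.8 |
| spring | 6.00 | 2.7 | 14.5 |
| spring | 12.0 | 7.1 | 17.2 |
| spring | 15.0 | 4.9 | 18.0 |
| spring | 25.0 | 9.8 | 13.4 |
| midnight | 2.00 | 0.7 | 11.0 |
| midnight | 4.00 | 0.6 | 18.4 |
| midnight | 6.00 | 1.7 | 21.8 |
| midnight | 12.0 | 7.2 | 24.9 |
| midnight | 25.0 | 15.7 | 21.4 |

(scatter of a reading: 1 percentage point)

* the flask with the highest amount of isomer of the product, in percent of the starting material charged ("all alike" if they lie within 1.5 percentage points) (alpha / epsilon / theta / gamma / all alike)
* final isomer of the product, as a percentage of the starting material charged, in alpha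
* final isomer of the product, as a percentage of the starting material charged, in epsilon
* final isomer of the product, as a percentage of the starting material charged, in theta
* final isomer of the product, as a percentage of the starting material charged, in gamma



Read across, the two peaks add up to 18.1% in dusk at 40.0 min, 23.2% in spring at 25.0 min and 37.1% in midnight at 25.0 min. The dusk sum already stood at 17.1% at 20.0 min, so it gains 1 percentage point between these two readings, and by this count 81.9% of the dusk charge is left at 40.0 min. The sums rise with the enzyme charged, and divided by it, spring gives 833 and midnight 838. That spread is about what a scatter of 1 point on each peak allows. Their mean with dusk, 859, is the turnover number: molecules of starting material converted per enzyme before the enzyme stops working.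

The fraction left follows from it. Theta repeats dusk, so this reckoning leaves 82.8% of its starting material. With dusk's isomer share of the sum, 53.6%, this reckoning puts 9.20% isomer of the product in theta. Dusk, spring and midnight charged equal starting material and second substrate, so the turnover number is a reading at one ratio of the two. A feed over 15 min changes that ratio while it lasts. This reckoning commits to the number anyway and leaves 82.8% in gamma and epsilon too.

The forecast names theta as the flask with the most isomer of the product, with 9.3% in alpha, 3.5% in epsilon, 9.7% in theta and 3.5% in gamma, and adds a reserve: “If enzyme death is turnover-linked instead, these would rise”. The reckoning above takes the road of that reserve, so for gamma and epsilon it differs from the forecast's printed values.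

Gamma holds 19.2% isomer of the product at 40.0 min, the most of the four, beside 11.4% in alpha, 2.84% in epsilon and 10.2% in theta.

    starting material + enzyme ⇌ complex A (K = 8.40 M⁻¹, k = 3.10 × 10⁵ M⁻¹ min⁻¹)
    complex A → enzyme + target (k = 340 min⁻¹)
    second substrate + enzyme ⇌ complex B (K = 5.50 M⁻¹, k = 30000 M⁻¹ min⁻¹)
    complex B → enzyme + second product (k = 150 min⁻¹)
    target ⇌ isomer of the product (K = 1.90, k = 0.0360 min⁻¹)
    capture agent + complex B → trapped intermediate (k = 150 M⁻¹ min⁻¹)

Over the first 15 min, the mean second substrate in gamma was 0.0337 M, half of theta's 0.0675 M. Gamma's two peaks give a turnover number of 1780, twice the value read from the earlier runs, and 64.4% of its starting material is left, not 82.8%. Epsilon, with its starting material fed, gives 271, and 94.6% of its starting material stands at 40.0 min.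

The earlier runs and the new flask come from a simulation with made-up constants, and the scatter is random.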